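## Retrosynthetic overview

1. The oxa-bridged core is cut by a biomimetic [4+2]: a 1-aryl isobenzofuran (from an arugosin-type hydroxymethyl benzophenone) adds to the C2=C3 bond of a remisporine-type (S)-cyclopentadienol chromone, setting four stereocentres at once.
2. Both partners are transient and are unveiled in one flask by one acid: lactol dehydration gives the diene, and an intramolecular vinylogous aldol condensation of a 2-methylchromone α-hydroxy aldehyde gives the cyclopentadiene ring of the dienophile.
3. The α-hydroxy aldehyde comes from an asymmetric formyl-anion addition to a chromone-3-glyoxylate, made by enaminone annulation (pyranone ring) from 3,5-dihydroxybenzyl alcohol.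
4. The benzophenone comes from a 2,6-dioxygenated aryllithium and a phthalide (lactone ring by directed ortho-metalation) from 2,5-dimethoxy-4-methylbenzaldehyde.
5. Ring order: phthalide lactone, then chromone pyranone, then in the last flask isobenzofuran furan ring, cyclopentadiene ring, and the oxa-bridged bicycle.

Assumption: the antipode of the bis-urea catalyst in step 13 is chosen, by analogy with simple aryl α-keto esters, to give the (R)-carbinol 22; the other antipode is equally available.

## Route

Step 1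
Reactants: 1 2,5-dimethoxy-4-methylbenzaldehyde
Product: 2 2,5-dimethoxy-4-methylbenzoic acid
Conditions: NaClO2, NaH2PO4, 2-methyl-2-butene, t-BuOH/H2O, 23 °C
Reagents that add atoms: sodium chlorite, [Na+].[O-]Cl=O
Why: Pinnick oxidation converts the aldehyde to the acid without chlorinating the electron-rich ring because 2-methyl-2-butene scavenges HOCl.

Step 2
Reactants: 2 2,5-dimethoxy-4-methylbenzoic acid
Product: 4 4,7-dimethoxy-5-methylisobenzofuran-1(3H)-one, via formyl acid 3 (not isolated)
Conditions: s-BuLi (2.2 equiv), TMEDA, THF, −78 °C; DMF; then MeOH, NaBH4, 0 °C; 2 M HCl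
Reagents that add atoms: N,N-dimethylformamide, CN(C)C=O
Why: Carboxylate-directed ortho-metalation lithiates the only C–H ortho to CO2Li (also ortho to OMe), DMF formylates it, and borohydride reduction with acid lactonisation gives the phthalide with its carbonyl on the ring carbon para to the methyl group.

Step 3
Reactants: 4 4,7-dimethoxy-5-methylisobenzofuran-1(3H)-one
Product: 5 4,7-dihydroxy-5-methylisobenzofuran-1(3H)-one
Conditions: BBr3 (3 equiv), CH2Cl2, −78 to 0 °C; H2O
Reagents that add atoms: none
Why: BBr3 aryl methyl ether cleavage frees both phenols while the lactone survives at low temperature.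

Step 4
Reactants: 5 4,7-dihydroxy-5-methylisobenzofuran-1(3H)-one
Product: 6 7-hydroxy-4-(3-hydroxy-3-methylbutoxy)-5-methylisobenzofuran-1(3H)-one
Conditions: K2CO3 (2 equiv), KI (cat.), DMF, 60 °C
Reagents that add atoms: 4-bromo-2-methylbutan-2-ol, CC(C)(O)CCBr
Why: Williamson etherification is site-selective because the 7-OH is hydrogen-bonded to the lactone carbonyl and its phenoxide is a poor nucleophile, so the 4-OH is alkylated (the selectivity known for 2,5-dihydroxybenzoates).

Step 5
Reactants: 6 7-hydroxy-4-(3-hydroxy-3-methylbutoxy)-5-methylisobenzofuran-1(3H)-one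
Product: 7 4-(3-hydroxy-3-methylbutoxy)-7-(methoxymethoxy)-5-methylisobenzofuran-1(3H)-one
Conditions: NaH (1.05 equiv), THF/DMF, 0 °C; MOMCl
Reagents that add atoms: chloromethyl methyl ether, COCCl
Why: O-alkylation of the sodium phenoxide (one equivalent of base does not deprotonate the tertiary alcohol) masks the acidic phenol before the organolithium step.

Step 6
Reactants: 8 resorcinol
Product: 9 1,3-bis(methoxymethoxy)benzene
Conditions: NaH (2.2 equiv), MOMCl, DMF, 0 to 23 °C
Reagents that add atoms: chloromethyl methyl ether, COCCl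
Why: Williamson-type MOM protection gives an arene that lithiates cleanly between its two directing groups.

Step 7
Reactants: 7 4-(3-hydroxy-3-methylbutoxy)-7-(methoxymethoxy)-5-methylisobenzofuran-1(3H)-one; 9 1,3-bis(methoxymethoxy)benzene
Product: 11 (2,6-dihydroxyphenyl)[6-hydroxy-2-(hydroxymethyl)-3-(3-hydroxy-3-methylbutoxy)-4-methylphenyl]methanone, via tris-MOM hydroxy ketone 10 (not isolated)
Conditions: 9 (3.2 equiv), n-BuLi (3.0 equiv), THF, 0 °C; add 7, −78 to 0 °C; then 1 M HCl in MeOH, 35 °C; aq. work-up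
Reagents that add atoms: none
Why: Directed ortho-metalation of 9 between its OMOM groups gives the aryllithium (one equivalent is spent on the tertiary OH), which adds once to the lactone carbonyl to give a stable lithium lactolate, and acidic methanolysis then removes the three MOM acetals.

Step 8
Reactants: 12 3,5-dihydroxybenzyl alcohol
Product: 13 1,3-bis(methoxymethoxy)-5-[(methoxymethoxy)methyl]benzene
Conditions: NaH (3.5 equiv), MOMCl, THF/DMF, 0 to 23 °C
Reagents that add atoms: chloromethyl methyl ether, COCCl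
Why: Williamson-type MOM protection of both phenols and the benzylic alcohol installs the directing groups and removes all acidic protons.

Step 9
Reactants: 13 1,3-bis(methoxymethoxy)-5-[(methoxymethoxy)methyl]benzene
Product: 14 1-{2,6-bis(methoxymethoxy)-4-[(methoxymethoxy)methyl]phenyl}ethan-1-one
Conditions: n-BuLi (1.1 equiv), THF, 0 °C; MeC(O)N(OMe)Me, −78 to 0 °C
Reagents that add atoms: N-methoxy-N-methylacetamide, CC(=O)N(C)OC
Why: Directed ortho-metalation at the position flanked by both OMOM groups followed by Weinreb ketone synthesis, whose chelated tetrahedral intermediate prevents over-addition.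

Step 10
Reactants: 14 1-{2,6-bis(methoxymethoxy)-4-[(methoxymethoxy)methyl]phenyl}ethan-1-one
Product: 15 (E)-1-{2,6-bis(methoxymethoxy)-4-[(methoxymethoxy)methyl]phenyl}-3-(dimethylamino)but-2-en-1-one
Conditions: MeC(OMe)2NMe2 (3 equiv), toluene, 110 °C
Reagents that add atoms: N,N-dimethylacetamide dimethyl acetal, COC(C)(OC)N(C)C
Why: Amide acetal condensation at the acetyl methyl gives the β-methyl enaminone, the masked 1,3-diketone needed for a 2-methylchromone.

Step 11
Reactants: 15 (E)-1-{2,6-bis(methoxymethoxy)-4-[(methoxymethoxy)methyl]phenyl}-3-(dimethylamino)but-2-en-1-one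
Product: 17 methyl 2-[5-hydroxy-7-(hydroxymethyl)-2-methyl-4-oxo-4H-chromen-3-yl]-2-oxoacetate, via acylated enaminone 16 (not isolated)
Conditions: ClC(O)CO2Me (1.3 equiv), pyridine, CH2Cl2, 0 to 23 °C; then 3 M HCl in MeOH, 45 °C
Reagents that add atoms: methyl chlorooxoacetate, COC(=O)C(Cl)=O
Why: C-acylation of the enaminone at its nucleophilic α-carbon, after which acid frees the phenols and one of them closes the pyranone by conjugate addition–elimination of dimethylamine (enaminone chromone annulation).

Step 12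
Reactants: 18 tert-butylhydrazine hydrochloride
Product: 19 formaldehyde tert-butylhydrazone
Conditions: 37% aq. CH2O, NaOH, H2O, 0 to 23 °C; extraction into toluene
Reagents that add atoms: formaldehyde, C=O
Why: Hydrazone condensation of the liberated hydrazine with formaldehyde gives a neutral formyl anion equivalent.

Step 13
Reactants: 17 methyl 2-[5-hydroxy-7-(hydroxymethyl)-2-methyl-4-oxo-4H-chromen-3-yl]-2-oxoacetate; 19 formaldehyde tert-butylhydrazone
Product: 22 methyl (2R)-2-hydroxy-2-[5-hydroxy-7-(hydroxymethyl)-2-methyl-4-oxo-4H-chromen-3-yl]-3-oxopropanoate, via diazene 20 (not isolated), via hydrazone 21 (not isolated)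
Conditions: 19 (2 equiv), BINAM-derived bis[3,5-bis(trifluoromethyl)phenyl]urea (10 mol %), toluene, −20 °C; then 2 M aq. HCl, THF, 23 °C
Reagents that add atoms: water, O
Why: Hydrogen-bond (bis-urea) catalysed asymmetric formal carbonyl-ene addition of the hydrazone to the α-keto ester sets the quaternary carbinol under catalyst control (R in 22, which becomes the (S)-C(OH)CO2Me centre of the target by a priority change only), and acid then tautomerises the diazene to the hydrazone and hydrolyses it to the aldehyde.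

Step 14
Reactants: 11 (2,6-dihydroxyphenyl)[6-hydroxy-2-(hydroxymethyl)-3-(3-hydroxy-3-methylbutoxy)-4-methylphenyl]methanone; 22 methyl (2R)-2-hydroxy-2-[5-hydroxy-7-(hydroxymethyl)-2-methyl-4-oxo-4H-chromen-3-yl]-3-oxopropanoate
Product: 25 aspergichromone A, via isobenzofuran 23 (not isolated), via cyclopentadienol 24 (not isolated)
Conditions: 11 (1.5 equiv), (PhO)2P(O)OH (0.3 equiv), 4 Å MS, degassed ClCH2CH2Cl (0.01 M), 50 °C, dark
Reagents that add atoms: none
Why: Proposed new method: one Brønsted acid dehydrates 11 through its cyclic hemiketal to the 1-arylisobenzofuran 23 and, via the 2-methylene-2H-chromen-4-ol tautomer of the protonated 2-methylchromone, closes 22 by intramolecular vinylogous aldol condensation to the cyclopentadienol 24, which forms slowly beside excess 23 (so cross-cycloaddition beats its own Diels–Alder dimerisation) and reacts at C2=C3 in a reversible [4+2] in which the unsubstituted diene terminus bonds to the electrophilic C2 ("ortho" rule) and the diene adds exo on the face carrying the C1–OH (O–H···O hydrogen bond to the furan oxygen, anti to CO2Me), so the (S)-carbinol centre fixes all four new stereocentres; the closest known reactions are acid-triggered isobenzofuran generation from lactols with Diels–Alder trapping, styryl condensations of 2-methylchromones, and the spontaneous Diels–Alder dimerisation of cyclopentadienyl chromones.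

## Compound list

1 | 2,5-dimethoxy-4-methylbenzaldehyde | COc1cc(C)c(OC)cc1C=O | starting material
2 | 2,5-dimethoxy-4-methylbenzoic acid | COc1cc(C)c(OC)cc1C(=O)O | intermediate
3 | 2-formyl-3,6-dimethoxy-4-methylbenzoic acid (lithium carboxylate in the flask) | COc1cc(C)c(OC)c(C=O)c1C(=O)O | intermediate
4 | 4,7-dimethoxy-5-methylisobenzofuran-1(3H)-one | COc1cc(C)c(OC)c2c1C(=O)OC2 | intermediate
5 | 4,7-dihydroxy-5-methylisobenzofuran-1(3H)-one | Cc1cc(O)c2c(c1O)COC2=O | intermediate
6 | 7-hydroxy-4-(3-hydroxy-3-methylbutoxy)-5-methylisobenzofuran-1(3H)-one | Cc1cc(O)c2c(c1OCCC(C)(C)O)COC2=O | intermediate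
7 | 4-(3-hydroxy-3-methylbutoxy)-7-(methoxymethoxy)-5-methylisobenzofuran-1(3H)-one | COCOc1cc(C)c(OCCC(C)(C)O)c2c1C(=O)OC2 | intermediate
8 | resorcinol | Oc1cccc(O)c1 | starting material
9 | 1,3-bis(methoxymethoxy)benzene | COCOc1cccc(OCOC)c1 | intermediate
10 | [2,6-bis(methoxymethoxy)phenyl][2-(hydroxymethyl)-3-(3-hydroxy-3-methylbutoxy)-6-(methoxymethoxy)-4-methylphenyl]methanone (open form of the lactol) | COCOc1cccc(OCOC)c1C(=O)c1c(OCOC)cc(C)c(OCCC(C)(C)O)c1CO | intermediate
11 | (2,6-dihydroxyphenyl)[6-hydroxy-2-(hydroxymethyl)-3-(3-hydroxy-3-methylbutoxy)-4-methylphenyl]methanone (open form of the lactol) | O=C(c1c(O)cccc1O)c1c(O)cc(C)c(OCCC(C)(C)O)c1CO | intermediate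
12 | 3,5-dihydroxybenzyl alcohol | OCc1cc(O)cc(O)c1 | starting material
13 | 1,3-bis(methoxymethoxy)-5-[(methoxymethoxy)methyl]benzene | COCOCc1cc(OCOC)cc(OCOC)c1 | intermediate
14 | 1-{2,6-bis(methoxymethoxy)-4-[(methoxymethoxy)methyl]phenyl}ethan-1-one | CC(=O)c1c(OCOC)cc(COCOC)cc1OCOC | intermediate
15 | (E)-1-{2,6-bis(methoxymethoxy)-4-[(methoxymethoxy)methyl]phenyl}-3-(dimethylamino)but-2-en-1-one | CN(C)/C(C)=C/C(=O)c1c(OCOC)cc(COCOC)cc1OCOC | intermediate
16 | methyl 3-{2,6-bis(methoxymethoxy)-4-[(methoxymethoxy)methyl]benzoyl}-4-(dimethylamino)-2-oxopent-3-enoate | COC(=O)C(=O)C(C(=O)c1c(OCOC)cc(COCOC)cc1OCOC)=C(C)N(C)C | intermediate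
17 | methyl 2-[5-hydroxy-7-(hydroxymethyl)-2-methyl-4-oxo-4H-chromen-3-yl]-2-oxoacetate | COC(=O)C(=O)c1c(C)oc2cc(CO)cc(O)c2c1=O | intermediate
18 | tert-butylhydrazine hydrochloride | CC(C)(C)NN.Cl | starting material
19 | formaldehyde tert-butylhydrazone | C=NNC(C)(C)C | intermediate
20 | methyl (2R)-3-[(E)-tert-butyldiazenyl]-2-hydroxy-2-[5-hydroxy-7-(hydroxymethyl)-2-methyl-4-oxo-4H-chromen-3-yl]propanoate | COC(=O)[C@](O)(C/N=N/C(C)(C)C)c1c(C)oc2cc(CO)cc(O)c2c1=O | intermediate
21 | methyl (2R,3E)-3-(2-tert-butylhydrazinylidene)-2-hydroxy-2-[5-hydroxy-7-(hydroxymethyl)-2-methyl-4-oxo-4H-chromen-3-yl]propanoate | COC(=O)[C@](O)(/C=N/NC(C)(C)C)c1c(C)oc2cc(CO)cc(O)c2c1=O | intermediate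
22 | methyl (2R)-2-hydroxy-2-[5-hydroxy-7-(hydroxymethyl)-2-methyl-4-oxo-4H-chromen-3-yl]-3-oxopropanoate | COC(=O)[C@](O)(C=O)c1c(C)oc2cc(CO)cc(O)c2c1=O | intermediate
23 | 1-(2,6-dihydroxyphenyl)-4-(3-hydroxy-3-methylbutoxy)-5-methyl-2-benzofuran-7-ol (isobenzofuran) | Oc1cccc(O)c1-c1occ2c(OCCC(C)(C)O)c(C)cc(O)c12 | intermediate
24 | methyl (1S)-1,8-dihydroxy-6-(hydroxymethyl)-9-oxo-1,9-dihydrocyclopenta[b]chromene-1-carboxylate | COC(=O)[C@@]1(O)c2c(oc3cc(CO)cc(O)c3c2=O)C=C1 | intermediate
25 | aspergichromone A (exo cycloadduct; cis ring fusion; (S)-C(OH)CO2Me with the OH on the face of the oxygen bridge and the ester on the convex face) | COC(=O)[C@@]1(O)c2c(oc3cc(CO)cc(O)c3c2=O)[C@H]2[C@@H]1[C@H]1O[C@]2(c2c(O)cccc2O)c2c(O)cc(C)c(OCCC(C)(C)O)c21 | target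

## Step count and weak points

Total: 14 steps (each one-flask sequence counted once). Longest linear sequence: 7 steps (steps 1, 2, 3, 4, 5, 7, 14).

**Step 14.** Risks: 24 dimerises, the aldol condensation is too slow under acid, the aldehyde alkylates the resorcinol ring, or the adduct aromatises. The fallback sets out from 22 (with 11) and returns at 25; it separates the two unveilings and makes the dienophile with base. DBU (THF, 0 °C) closes 22 by a discrete intramolecular vinylogous aldol addition to the diol methyl (1R)-1,2,8-trihydroxy-6-(hydroxymethyl)-9-oxo-1,2,3,9-tetrahydrocyclopenta[b]chromene-1-carboxylate F1 (2-epimers). Ac2O/pyridine/DMAP gives the triacetate methyl (1R)-2,8-diacetoxy-6-(acetoxymethyl)-1-hydroxy-9-oxo-1,2,3,9-tetrahydrocyclopenta[b]chromene-1-carboxylate F2, with the tertiary OH untouched. Compound 11 is dehydrated alone to 23 (CSA, 4 Å MS, CH2Cl2), the acid is quenched with excess Et3N (or DBU), and F2 is added slowly. E1cB loss of acetic acid then releases methyl (1S)-8-acetoxy-6-(acetoxymethyl)-1-hydroxy-9-oxo-1,9-dihydrocyclopenta[b]chromene-1-carboxylate F3 only in the presence of the diene. The cycloadduct di-O-acetyl aspergichromone A F4 is deacetylated with K2CO3 in MeOH at 0 °C to give 25.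

**Step 13.** Risks: the ketone is flanked by the 2-methyl group and the C4 carbonyl, so addition may be slow or poorly selective, and the hydrazone nitrogen can attack the chromone. The fallback sets out from 15 and returns at 22; it forms the quaternary centre before the pyranone exists and moves the asymmetric step to the bond to the future chromone C3. Methyl (E)-3-methoxyacrylate is oxidised with mCPBA in MeOH to methyl 2-hydroxy-3,3-dimethoxypropanoate F5, then with Dess–Martin periodinane to methyl 3,3-dimethoxy-2-oxopropanoate F6. [Cu(t-Bu-box)](OTf)2 (10 mol %, antipode chosen for the R centre) binds F6 through its 1,2-dicarbonyl unit, and the enaminone α-carbon of 15 adds to the ketone (Evans-type pyruvate aldol addition). This gives methyl (2R)-3-{2,6-bis(methoxymethoxy)-4-[(methoxymethoxy)methyl]benzoyl}-2-(dimethoxymethyl)-4-(dimethylamino)-2-hydroxypent-3-enoate F7. HCl in MeOH removes the MOM groups and closes the chromone with loss of dimethylamine to give the acetal methyl (2R)-2-hydroxy-2-[5-hydroxy-7-(hydroxymethyl)-2-methyl-4-oxo-4H-chromen-3-yl]-3,3-dimethoxypropanoate F8. Aqueous trifluoroacetic acid hydrolyses the acetal to 22.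

**Step 7.** Risk: the 2,6-disubstituted aryllithium may not add to the ortho-substituted lactone carbonyl. The fallback sets out from 7 and returns at 10; it lowers the electrophile to the aldehyde oxidation level and re-oxidises. DIBAL-H (CH2Cl2, −78 °C) reduces 7 to the lactol 4-(3-hydroxy-3-methylbutoxy)-7-(methoxymethoxy)-5-methyl-1,3-dihydroisobenzofuran-1-ol F9. Lithiated 9 (excess) adds to its ring-opened hydroxy aldehyde form to give the diol [2,6-bis(methoxymethoxy)phenyl][2-(hydroxymethyl)-3-(3-hydroxy-3-methylbutoxy)-6-(methoxymethoxy)-4-methylphenyl]methanol F10. DDQ (CH2Cl2, 0 °C) oxidises the doubly activated diaryl carbinol to the ketone 10; oxidation at the primary alcohol instead would give the isomeric lactol, which leads to the same isobenzofuran 23. The acidic methanolysis of step 7 then gives 11.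

## Further compounds

F1 | step 14 | methyl (1R)-1,2,8-trihydroxy-6-(hydroxymethyl)-9-oxo-1,2,3,9-tetrahydrocyclopenta[b]chromene-1-carboxylate | COC(=O)[C@@]1(O)c2c(oc3cc(CO)cc(O)c3c2=O)CC1O
F2 | step 14 | methyl (1R)-2,8-diacetoxy-6-(acetoxymethyl)-1-hydroxy-9-oxo-1,2,3,9-tetrahydrocyclopenta[b]chromene-1-carboxylate | COC(=O)[C@@]1(O)c2c(oc3cc(COC(C)=O)cc(OC(C)=O)c3c2=O)CC1OC(C)=O
F3 | step 14 | methyl (1S)-8-acetoxy-6-(acetoxymethyl)-1-hydroxy-9-oxo-1,9-dihydrocyclopenta[b]chromene-1-carboxylate | COC(=O)[C@@]1(O)c2c(oc3cc(COC(C)=O)cc(OC(C)=O)c3c2=O)C=C1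
F4 | step 14 | di-O-acetyl aspergichromone A (chromone aryl acetate and benzylic acetate) | COC(=O)[C@@]1(O)c2c(oc3cc(COC(C)=O)cc(OC(C)=O)c3c2=O)[C@H]2[C@@H]1[C@H]1O[C@]2(c2c(O)cccc2O)c2c(O)cc(C)c(OCCC(C)(C)O)c21
F5 | step 13 | methyl 2-hydroxy-3,3-dimethoxypropanoate | COC(=O)C(O)C(OC)OC
F6 | step 13 | methyl 3,3-dimethoxy-2-oxopropanoate | COC(=O)C(=O)C(OC)OC
F7 | step 13 | methyl (2R)-3-{2,6-bis(methoxymethoxy)-4-[(methoxymethoxy)methyl]benzoyl}-2-(dimethoxymethyl)-4-(dimethylamino)-2-hydroxypent-3-enoate | COC(=O)[C@](O)(C(OC)OC)C(C(=O)c1c(OCOC)cc(COCOC)cc1OCOC)=C(C)N(C)C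
F8 | step 13 | methyl (2R)-2-hydroxy-2-[5-hydroxy-7-(hydroxymethyl)-2-methyl-4-oxo-4H-chromen-3-yl]-3,3-dimethoxypropanoate | COC(=O)[C@](O)(C(OC)OC)c1c(C)oc2cc(CO)cc(O)c2c1=O
F9 | step 7 | 4-(3-hydroxy-3-methylbutoxy)-7-(methoxymethoxy)-5-methyl-1,3-dihydroisobenzofuran-1-ol | OC1OCc2c1c(OCOC)cc(C)c2OCCC(C)(C)O
F10 | step 7 | [2,6-bis(methoxymethoxy)phenyl][2-(hydroxymethyl)-3-(3-hydroxy-3-methylbutoxy)-6-(methoxymethoxy)-4-methylphenyl]methanol | COCOc1cccc(OCOC)c1C(O)c1c(OCOC)cc(C)c(OCCC(C)(C)O)c1CO
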